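Atom labels C1–C20 follow prostaglandin numbering: C1 is the carboxyl carbon, C8–C12 the ring, C15 the ketone carbon.

## Analysis of the target

15-Keto-PGF2alpha is a C20 prostanoid built on a cyclopentane (C8–C12). C8 carries a seven-carbon acid chain with a Z alkene at C5=C6, and C12 carries an eight-carbon chain whose E alkene C13=C14 is conjugated with the C15 ketone. The four stereocentres all sit on the ring (C8 R, C9 S, C11 R, C12 R). The hydroxyls at C9 and C11 and the C8 chain lie on one face, and the C12 chain lies on the other, trans to both of its neighbours. The chains hold no stereocentre, because C15 is a ketone. The enone is the fragile part: it is a Michael acceptor, it is reduced by hydrides and attacked by ylides, and it makes C12–H gamma-acidic, so base can epimerise C12 or expel the C11 oxygen through the dienolate. The Z alkene must survive without isomerisation or reduction, and the free acid and 1,3-diol limit the final steps. The ring stereochemistry can be bought, so the real difficulty is to carry C15 at the ketone level through the hydride and ylide steps that build the upper chain, without a reduce-and-reoxidise detour. The strategy rests on the C13=C14–C15(=O) unit being a dehydrated aldol (oxygen on C13, carbonyl at C15). That aldol corresponds to a 3-pentyl-2-isoxazoline whose O1–C5 is C13–O, C4 is C14 and C3 is C15, and this ring is the adduct of a C12 vinyl group with hexanenitrile oxide.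

## Retrosynthetic reasoning

**20 to 19 to 18.** The last operations only remove the methyl ester and the two silyl ethers. They are placed at the end because a free acid would add to the dipole 13 and free ring hydroxyls would compete in the later sulfonylation. The forward steps must avoid any base able to form the dienolate of the enone, so desilylation is acidic and the ester is opened enzymatically.

**18 to 16 (through 17).** The C13=C14 double bond is traced back to a hydroxyl on C13 beta to the C15 ketone. Elimination of a beta-sulfonyloxy ketone can only give the conjugated alkene, and the E isomer is the stable one. The step also erases C13 as a stereocentre, so both C13 epimers of 16 converge on 18.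

**16 to 14 (through 15).** The C13 hydroxyl and the C15 carbonyl are tied together through nitrogen as a 2-isoxazoline. This keeps C15 at the ketone oxidation level but hides it as a cyclic oxime ether. The forward step must break only the N–O bond and hydrolyse imine 15, leaving the Z alkene, the ester and the silyl ethers alone.

**14 to 10 and 13 (key disconnection).** The C14–C15 and C13–O bonds are cut together. This is the one cut that brings in the whole C15–C20 segment with C15 already oxidised and leaves only a vinyl group on C12 of 10. The dipole 13 is reached from hydroximoyl chloride 12 by loss of HCl, and 12 from oxime 11 by chlorination. The forward reaction must place oxygen on C13 and must prefer the vinyl group over C5=C6.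

**10 to 9 to 8.** Only protecting groups change. The two silyl ethers leave the later C13 hydroxyl as the only free one, and the methyl ester keeps the carboxylate away from the dipole.

**8 to 5 and 7.** The C5=C6 bond is cut. A non-stabilised ylide 7, made from phosphonium salt 6, reacts with the masked aldehyde of lactol 5, gives the Z alkene and frees the C9 hydroxyl in the same step.

**5 to 4 to 3.** The lactol comes from the lactone by partial reduction, after the benzoate has been removed so that it does not consume hydride unpredictably.

**3 to 2 to 1.** The vinyl group is cut at C13=C14 back to aldehyde 2, which is the oxidation product of the commercial lactone 1. Compound 1 already holds all four ring stereocentres and keeps the C9 oxygen and C6 tied up as a lactone. An assembly of the ring by tandem conjugate addition and enolate alkylation on a cyclopentenone was weighed for 10 and set aside. Alkylation of a beta-silyloxy cyclopentanone enolate is prone to proton transfer and loss of the silyloxy group, and that would put risk ahead of the key step.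

## Alternatives that were turned down

**Alternative 1: enzymatic double dioxygenation.**
- Disconnection: the ring bond C8–C12 and the oxygens at C9, C11 and C15 are all traced back to the acyclic tetraene acid arachidonic acid A1.
- Forward key step: in the cyclooxygenase site of prostaglandin H synthase, a C13 radical is oxygenated at C11. The peroxyl radical closes onto C9, the C8 radical closes onto C12, and a second oxygenation at C15 gives prostaglandin G2 A2.
- For it: one operation sets all four ring stereocentres, both alkenes and an oxygen at C15 without any protecting group. On step count and stereocontrol it is stronger than the chosen route.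
- Against it: A2 is a strained endoperoxide and hydroperoxide that is short-lived in aqueous buffer. The enzyme inactivates itself during turnover, so the step is confined to very small scale. The endoperoxide must then be reduced to the 9,11-diol without rearrangement to keto alcohols, and C15 must still be brought from hydroperoxide to ketone.
- Comparison: the chosen route is longer, but offers isolable, stable intermediates, ordinary preparative scale and independence from an enzyme preparation.

**Alternative 2: cyclopropylcarbinyl solvolysis.**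
- Disconnection: the C11–O bond is cut and C11 is reconnected to C13. C11, C12 and C13 then form a cyclopropane fused to the five-membered ring, and C14–C15 carry an epoxide, as in methyl (Z)-7-[3-acetoxy-6-(3-pentyloxiran-2-yl)bicyclo[3.1.0]hexan-2-yl]hept-5-enoate A3.
- Forward key step: acid opens the epoxide towards C14. The resulting cyclopropylcarbinyl cation breaks the C11–C13 bond while a hydroxylic nucleophile enters at C11 from the face opposite C13. This gives prostaglandin F2alpha methyl ester 9-acetate A4 as a mixture of C15 epimers, with the E alkene at C13=C14.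
- For it: the step creates the C11 stereocentre by inversion, the E alkene and the C15 oxygen together. The lack of control at C15 does not matter here because C15 ends as a ketone, so on that point it matches the chosen route, whose only new centre (C13) is also erased.
- Against it: cyclopropylcarbinyl cations partition between several capture and elimination paths, so only part of the material follows the homoallylic route. A3 is itself a long synthesis. After the key step an allylic oxidation at C15 and removal of acetate and ester remain, and the base for the acetate either meets the enone or must come before the oxidation.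
- Comparison: the chosen route takes C11 from lactone 1, brings C15 in at the ketone level with no redox correction, and asks only regio- and chemoselectivity of its key step.

**Alternative 3: alkynal hydroacylation.**
- Disconnection: the ring bond C9–C10 is cut, which opens the ring to (2R,3R)-2-[2-(tert-butyldimethylsilyloxy)ethyl]-3-[(4-methoxybenzyloxy)methyl]pent-4-ynal A5, with C9 as the aldehyde and C10–C11 as the terminal alkyne.
- Forward key step: a cationic rhodium diphosphine catalyst inserts into the aldehyde C–H bond, adds the acyl hydride across the alkyne in a trans sense and reductively eliminates to form C9–C10. The product is (4S,5R)-5-[2-(tert-butyldimethylsilyloxy)ethyl]-4-[(4-methoxybenzyloxy)methyl]cyclopent-2-en-1-one A6.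
- For it: the ring is built catalytically and with full atom economy from an acyclic precursor, no chiral bicycle has to be bought, and ring analogues are easy to reach. On these points it is stronger.
- Against it: A6 holds only C8 and C12. The C11 hydroxyl must still be introduced trans to C12 and C9 reduced to the alpha alcohol. Both chains are short stubs that each need deprotection, oxidation and olefination. The lower enone would have to be made from a C12 aldehyde beside an oxygenated C11 and then carried past a basic Wittig step and a ketone reduction, which is the problem the isoxazoline avoids. A5 also needs its own enantio- and diastereoselective synthesis.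
- Comparison: the step count would clearly exceed the thirteen steps of the chosen route, which starts from a ring that already has its four stereocentres and its oxygens.

Key step: step 9

## Route

Remark: the CIP label of ring carbon C12 (cyclopentyl C2) reads R in 10, S in 14–16 and R again in 17–20. This comes only from changes in substituent priority; the centre itself is never touched.

Assumption: hexanal oxime 11 is used as the commercial mixture of E and Z isomers; both are chlorinated to the same hydroximoyl chloride 12.

Step 1
Reactants: 1 (3aR,4S,5R,6aS)-4-(hydroxymethyl)-2-oxohexahydro-2H-cyclopenta[b]furan-5-yl benzoate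
Product: 2 (3aR,4R,5R,6aS)-4-formyl-2-oxohexahydro-2H-cyclopenta[b]furan-5-yl benzoate
Conditions: Dess–Martin periodinane, CH2Cl2, 0 °C to rt; crude aldehyde used at once
Reagents that add atoms: none
Why: Dess–Martin oxidation takes the primary alcohol to the aldehyde without amine base, so the beta-benzoyloxy aldehyde should neither lose benzoate nor epimerise at C12.

Step 2
Reactants: 2 (3aR,4R,5R,6aS)-4-formyl-2-oxohexahydro-2H-cyclopenta[b]furan-5-yl benzoate
Product: 3 (3aR,4R,5R,6aS)-2-oxo-4-vinylhexahydro-2H-cyclopenta[b]furan-5-yl benzoate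
Conditions: CH2I2, Zn, Ti(OiPr)4, THF, rt
Reagents that add atoms: diiodomethane, C(I)I
Why: Takai methylenation: the geminal dizinc reagent formed from CH2I2 and Zn adds to the aldehyde and eliminates to the terminal alkene under non-basic conditions. Esters and lactones are not attacked, and the absence of base protects the benzoate and the C12 centre.

Step 3
Reactants: 3 (3aR,4R,5R,6aS)-2-oxo-4-vinylhexahydro-2H-cyclopenta[b]furan-5-yl benzoate
Product: 4 (3aR,4R,5R,6aS)-5-hydroxy-4-vinylhexahydro-2H-cyclopenta[b]furan-2-one
Conditions: K2CO3 (cat.), MeOH, rt; then aq. HCl to pH 3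
Reagents that add atoms: none
Why: Base-catalysed transesterification removes the benzoate as its methyl ester; any lactone opened by methoxide should close again on acidification because the cis-fused gamma-lactone is favoured.

Step 4
Reactants: 4 (3aR,4R,5R,6aS)-5-hydroxy-4-vinylhexahydro-2H-cyclopenta[b]furan-2-one
Product: 5 (3aR,4R,5R,6aS)-4-vinylhexahydro-2H-cyclopenta[b]furan-2,5-diol (lactol; both anomers)
Conditions: i-Bu2AlH (2.5 equiv), CH2Cl2, −78 °C; aq. potassium sodium tartrate work-up
Reagents that add atoms: none
Why: Partial reduction of the gamma-lactone stops at the tetrahedral aluminium hemiacetal at low temperature; one equivalent of hydride is used up by the free hydroxyl, and the vinyl group is inert.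

Step 5
Reactants: 5 (3aR,4R,5R,6aS)-4-vinylhexahydro-2H-cyclopenta[b]furan-2,5-diol; 6 (4-carboxybutyl)triphenylphosphonium bromide
Product: 8 (Z)-7-[(1R,2R,3R,5S)-3,5-dihydroxy-2-vinylcyclopentyl]hept-5-enoic acid, via carboxylate ylide 7 (not isolated)
Conditions: 6 (4 equiv), KOtBu (8 equiv), THF, 0 °C; then 5, 0 °C to rt; acidic work-up
Reagents that add atoms: none
Why: Wittig olefination of the open hydroxy-aldehyde form of the lactol with a non-stabilised ylide under lithium-free conditions; kinetic formation of the cis-oxaphosphetane should give the Z alkene. Excess ylide covers the acidic hydroxyls, and the C9 hydroxyl is released in the same step.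

Step 6
Reactants: 8 (Z)-7-[(1R,2R,3R,5S)-3,5-dihydroxy-2-vinylcyclopentyl]hept-5-enoic acid
Product: 9 methyl (Z)-7-[(1R,2R,3R,5S)-3,5-dihydroxy-2-vinylcyclopentyl]hept-5-enoate
Conditions: MeI, K2CO3, DMF, rt
Reagents that add atoms: iodomethane, CI
Why: SN2 alkylation of the carboxylate; under carbonate the secondary alcohols are not deprotonated and stay free.

Step 7
Reactants: 9 methyl (Z)-7-[(1R,2R,3R,5S)-3,5-dihydroxy-2-vinylcyclopentyl]hept-5-enoate
Product: 10 methyl (Z)-7-[(1R,2R,3R,5S)-3,5-bis(tert-butyldimethylsilyloxy)-2-vinylcyclopentyl]hept-5-enoate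
Conditions: TBSCl, imidazole, DMF, rt to 40 °C
Reagents that add atoms: tert-butyldimethylsilyl chloride, CC(C)(C)[Si](C)(C)Cl
Why: Imidazole-promoted silylation of both secondary ring alcohols; the groups remove nucleophilic OH before the dipole is generated and leave the later C13 hydroxyl as the only one free.

Step 8
Reactants: 11 hexanal oxime
Product: 12 N-hydroxyhexanimidoyl chloride
Conditions: N-chlorosuccinimide, DMF, 0 °C to rt; extractive work-up, used crude
Reagents that add atoms: N-chlorosuccinimide, O=C1CCC(=O)N1Cl
Why: Electrophilic chlorination of the aldoxime carbon gives the hydroximoyl chloride. It is made separately so that no active chlorine meets the alkenes of 10.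

Step 9
Reactants: 10 methyl (Z)-7-[(1R,2R,3R,5S)-3,5-bis(tert-butyldimethylsilyloxy)-2-vinylcyclopentyl]hept-5-enoate; 12 N-hydroxyhexanimidoyl chloride
Product: 14 methyl (Z)-7-[(1R,2S,3R,5S)-3,5-bis(tert-butyldimethylsilyloxy)-2-(3-pentyl-4,5-dihydroisoxazol-5-yl)cyclopentyl]hept-5-enoate (both epimers at C13), via hexanenitrile oxide 13 (not isolated)
Conditions: 12 (3 equiv), Et3N (3.3 equiv, syringe pump over 12 h), Et2O, 0 °C to rt
Reagents that add atoms: none
Why: Et3N removes HCl from 12 to give nitrile oxide 13, which adds to the C13=C14 vinyl group of 10 in a concerted, asynchronous, suprafacial (3+2) cycloaddition; the closest known reaction type is the Huisgen nitrile oxide–alkene cycloaddition used to mask aldols as 2-isoxazolines. The isoxazoline ring closes in this single intermolecular pericyclic event, with the C14–C15 and C13–O bonds formed together, so no separate cyclisation mode has to be met. Regiochemistry follows from the unhindered terminal carbon C14 bonding to the dipole carbon, which puts oxygen on C13 and gives the 5-substituted isoxazoline. The only new stereocentre, C13, is set by which face of the vinyl group is approached, under the influence of the neighbouring C12 centre; the selectivity is expected to be modest and does not matter because C13 becomes sp2 in step 11. Chemoselectivity for the vinyl group over C5=C6 is needed and rests on the much lower dipolarophilicity of 1,2-disubstituted Z alkenes towards nitrile oxides. Slow addition of base keeps the concentration of 13 low so that dimerisation to the furoxan is held back, and the excess of 12 makes up for what is lost that way. The silyl ethers and the methyl ester are inert to the dipole, whereas a free acid or free hydroxyls could add to it, which is why 10 is fully protected.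

Step 10
Reactants: 14 methyl (Z)-7-[(1R,2S,3R,5S)-3,5-bis(tert-butyldimethylsilyloxy)-2-(3-pentyl-4,5-dihydroisoxazol-5-yl)cyclopentyl]hept-5-enoate
Product: 16 methyl (Z)-7-[(1R,2S,3R,5S)-3,5-bis(tert-butyldimethylsilyloxy)-2-(1-hydroxy-3-oxooctyl)cyclopentyl]hept-5-enoate (C13 epimers), via beta-hydroxy imine 15 (not isolated)
Conditions: Mo(CO)6 (0.6 equiv), MeCN/H2O 15:1, 80 °C
Reagents that add atoms: water, O
Why: Zerovalent molybdenum binds the ring nitrogen and cleaves the weak N–O bond reductively; the beta-hydroxy imine is hydrolysed in the wet solvent to the ketone. Unlike hydrogenolysis, this method leaves isolated alkenes, esters and silyl ethers untouched.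

Step 11
Reactants: 16 methyl (Z)-7-[(1R,2S,3R,5S)-3,5-bis(tert-butyldimethylsilyloxy)-2-(1-hydroxy-3-oxooctyl)cyclopentyl]hept-5-enoate
Product: 18 methyl (Z)-7-[(1R,2R,3R,5S)-3,5-bis(tert-butyldimethylsilyloxy)-2-[(E)-3-oxooct-1-enyl]cyclopentyl]hept-5-enoate, via C13 mesylate 17 (not isolated)
Conditions: MsCl, Et3N (excess), CH2Cl2, 0 °C to rt
Reagents that add atoms: none
Why: The only free hydroxyl is sulfonylated, and the beta-mesyloxy ketone then undergoes E1cB elimination through the C14 enolate to the conjugated enone, with the E geometry as the stable one. Both C13 epimers converge, and the amine is too weak to deprotonate C12.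

Step 12
Reactants: 18 methyl (Z)-7-[(1R,2R,3R,5S)-3,5-bis(tert-butyldimethylsilyloxy)-2-[(E)-3-oxooct-1-enyl]cyclopentyl]hept-5-enoate
Product: 19 methyl (Z)-7-[(1R,2R,3R,5S)-3,5-dihydroxy-2-[(E)-3-oxooct-1-enyl]cyclopentyl]hept-5-enoate
Conditions: HF·pyridine, pyridine/THF, 0 °C to rt
Reagents that add atoms: none
Why: Acidic fluoride cleaves both silyl ethers through the strong Si–F bond. A basic fluoride source is avoided so that no dienolate forms that could epimerise C12 or expel the C11 oxygen.

Step 13
Reactants: 19 methyl (Z)-7-[(1R,2R,3R,5S)-3,5-dihydroxy-2-[(E)-3-oxooct-1-enyl]cyclopentyl]hept-5-enoate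
Product: 20 (Z)-7-[(1R,2R,3R,5S)-3,5-dihydroxy-2-[(E)-3-oxooct-1-enyl]cyclopentyl]hept-5-enoic acid (15-keto-PGF2alpha)
Conditions: porcine liver esterase, pH 7 sodium phosphate buffer (NaH2PO4/Na2HPO4), acetone co-solvent, 30 °C
Reagents that add atoms: water, O
Why: Enzymatic ester hydrolysis through an acyl-enzyme intermediate at neutral pH, a standard way to open prostaglandin methyl esters; the enone never meets hydroxide.

## Compound list

1 | (3aR,4S,5R,6aS)-4-(hydroxymethyl)-2-oxohexahydro-2H-cyclopenta[b]furan-5-yl benzoate | OC[C@@H]1[C@@H](CC(=O)O2)[C@@H]2C[C@H]1OC(=O)c1ccccc1 | starting material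
2 | (3aR,4R,5R,6aS)-4-formyl-2-oxohexahydro-2H-cyclopenta[b]furan-5-yl benzoate | O=C[C@@H]1[C@@H](CC(=O)O2)[C@@H]2C[C@H]1OC(=O)c1ccccc1 | intermediate
3 | (3aR,4R,5R,6aS)-2-oxo-4-vinylhexahydro-2H-cyclopenta[b]furan-5-yl benzoate | C=C[C@@H]1[C@@H](CC(=O)O2)[C@@H]2C[C@H]1OC(=O)c1ccccc1 | intermediate
4 | (3aR,4R,5R,6aS)-5-hydroxy-4-vinylhexahydro-2H-cyclopenta[b]furan-2-one | C=C[C@@H]1[C@@H](CC(=O)O2)[C@@H]2C[C@H]1O | intermediate
5 | (3aR,4R,5R,6aS)-4-vinylhexahydro-2H-cyclopenta[b]furan-2,5-diol (both anomers) | C=C[C@@H]1[C@@H](CC(O)O2)[C@@H]2C[C@H]1O | intermediate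
6 | (4-carboxybutyl)triphenylphosphonium bromide | OC(=O)CCCC[P+](c1ccccc1)(c1ccccc1)c1ccccc1.[Br-] | starting material
7 | potassium 5-(triphenylphosphoranylidene)pentanoate (carboxylate ylide) | [K+].[O-]C(=O)CCCC=P(c1ccccc1)(c1ccccc1)c1ccccc1 | intermediate (not isolated)
8 | (Z)-7-[(1R,2R,3R,5S)-3,5-dihydroxy-2-vinylcyclopentyl]hept-5-enoic acid | C=C[C@@H]1[C@@H](C/C=C\CCCC(=O)O)[C@@H](O)C[C@H]1O | intermediate
9 | methyl (Z)-7-[(1R,2R,3R,5S)-3,5-dihydroxy-2-vinylcyclopentyl]hept-5-enoate | C=C[C@@H]1[C@@H](C/C=C\CCCC(=O)OC)[C@@H](O)C[C@H]1O | intermediate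
10 | methyl (Z)-7-[(1R,2R,3R,5S)-3,5-bis(tert-butyldimethylsilyloxy)-2-vinylcyclopentyl]hept-5-enoate | C=C[C@@H]1[C@@H](C/C=C\CCCC(=O)OC)[C@@H](O[Si](C)(C)C(C)(C)C)C[C@H]1O[Si](C)(C)C(C)(C)C | intermediate
11 | hexanal oxime | CCCCCC=NO | starting material
12 | N-hydroxyhexanimidoyl chloride | CCCCCC(Cl)=NO | intermediate
13 | hexanenitrile oxide | CCCCCC#[N+][O-] | intermediate (not isolated)
14 | methyl (Z)-7-[(1R,2S,3R,5S)-3,5-bis(tert-butyldimethylsilyloxy)-2-(3-pentyl-4,5-dihydroisoxazol-5-yl)cyclopentyl]hept-5-enoate (both epimers at the isoxazoline C5) | CCCCCC1=NOC(C1)[C@@H]2[C@@H](C/C=C\CCCC(=O)OC)[C@@H](O[Si](C)(C)C(C)(C)C)C[C@H]2O[Si](C)(C)C(C)(C)C | intermediate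
15 | methyl (Z)-7-[(1R,2S,3R,5S)-3,5-bis(tert-butyldimethylsilyloxy)-2-(1-hydroxy-3-iminooctyl)cyclopentyl]hept-5-enoate | CCCCCC(=N)CC(O)[C@@H]1[C@@H](C/C=C\CCCC(=O)OC)[C@@H](O[Si](C)(C)C(C)(C)C)C[C@H]1O[Si](C)(C)C(C)(C)C | intermediate (not isolated)
16 | methyl (Z)-7-[(1R,2S,3R,5S)-3,5-bis(tert-butyldimethylsilyloxy)-2-(1-hydroxy-3-oxooctyl)cyclopentyl]hept-5-enoate (C13 epimers) | CCCCCC(=O)CC(O)[C@@H]1[C@@H](C/C=C\CCCC(=O)OC)[C@@H](O[Si](C)(C)C(C)(C)C)C[C@H]1O[Si](C)(C)C(C)(C)C | intermediate
17 | methyl (Z)-7-[(1R,2R,3R,5S)-3,5-bis(tert-butyldimethylsilyloxy)-2-[1-(methylsulfonyloxy)-3-oxooctyl]cyclopentyl]hept-5-enoate | CCCCCC(=O)CC(OS(C)(=O)=O)[C@@H]1[C@@H](C/C=C\CCCC(=O)OC)[C@@H](O[Si](C)(C)C(C)(C)C)C[C@H]1O[Si](C)(C)C(C)(C)C | intermediate (not isolated)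
18 | methyl (Z)-7-[(1R,2R,3R,5S)-3,5-bis(tert-butyldimethylsilyloxy)-2-[(E)-3-oxooct-1-enyl]cyclopentyl]hept-5-enoate | CCCCCC(=O)/C=C/[C@@H]1[C@@H](C/C=C\CCCC(=O)OC)[C@@H](O[Si](C)(C)C(C)(C)C)C[C@H]1O[Si](C)(C)C(C)(C)C | intermediate
19 | methyl (Z)-7-[(1R,2R,3R,5S)-3,5-dihydroxy-2-[(E)-3-oxooct-1-enyl]cyclopentyl]hept-5-enoate | CCCCCC(=O)/C=C/[C@@H]1[C@@H](C/C=C\CCCC(=O)OC)[C@@H](O)C[C@H]1O | intermediate
20 | (Z)-7-[(1R,2R,3R,5S)-3,5-dihydroxy-2-[(E)-3-oxooct-1-enyl]cyclopentyl]hept-5-enoic acid (15-keto-PGF2alpha) | CCCCCC(=O)/C=C/[C@@H]1[C@@H](C/C=C\CCCC(=O)O)[C@@H](O)C[C@H]1O | target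

## Step count and least certain steps

Total step count: 13. Longest linear sequence: 12 steps (steps 1–7 and 9–13, from 1); step 8 is a one-step branch from 11.

**Step 9 (key step).** The most likely failure is that 13 dimerises to the furoxan faster than it adds to a vinyl group flanked by two ring substituents, so that conversion stays incomplete. A smaller risk is competing addition to C5=C6. The fallback gives up the masked enone, sets out from 2 and returns at 20. Horner–Wadsworth–Emmons olefination of 2 with dimethyl (2-oxoheptyl)phosphonate (LiCl, i-Pr2NEt, MeCN) should give (3aR,4R,5R,6aS)-2-oxo-4-[(E)-3-oxooct-1-enyl]hexahydro-2H-cyclopenta[b]furan-5-yl benzoate F1. Because this ketone would not survive the hydride and ylide steps, Luche reduction (NaBH4, CeCl3·7H2O, MeOH) takes it to (3aR,4R,5R,6aS)-4-[(E)-3-hydroxyoct-1-enyl]-2-oxohexahydro-2H-cyclopenta[b]furan-5-yl benzoate F2, with both C15 epimers carried on. K2CO3 in MeOH then gives (3aR,4R,5R,6aS)-5-hydroxy-4-[(E)-3-hydroxyoct-1-enyl]hexahydro-2H-cyclopenta[b]furan-2-one F3, and i-Bu2AlH gives (3aR,4R,5R,6aS)-4-[(E)-3-hydroxyoct-1-enyl]hexahydro-2H-cyclopenta[b]furan-2,5-diol F4. Wittig reaction with ylide 7 gives (Z)-7-[(1R,2R,3R,5S)-3,5-dihydroxy-2-[(E)-3-hydroxyoct-1-enyl]cyclopentyl]hept-5-enoic acid F5, which is prostaglandin F2alpha together with its C15 epimer. DDQ in dioxane should oxidise only the allylic C15 hydroxyl and bring both epimers to 20.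

**Step 2.** The sensitive aldehyde may lose benzoate by beta-elimination or epimerise at C12 before methylene transfer is complete, or the transfer may be sluggish. The fallback is a Peterson olefination that sets out from 2 and returns at 3. Addition of Me3SiCH2MgCl with CeCl3 in THF at −78 °C should give (3aR,4S,5R,6aS)-4-[1-hydroxy-2-(trimethylsilyl)ethyl]-2-oxohexahydro-2H-cyclopenta[b]furan-5-yl benzoate F6 as carbinol epimers. BF3·OEt2 in CH2Cl2 then induces anti-elimination to 3.

**Step 10.** Heating with the molybdenum carbonyl may isomerise C5=C6 from Z to E, or the beta-hydroxy imine or ketone may fragment by retro-aldol cleavage. The fallback opens the ring without reduction, sets out from 14 and returns at 18, so that step 11 is bypassed as well. LiN(iPr)2 in excess (THF, −78 to 0 °C) deprotonates C14, and the anion expels the ring oxygen from C13. This gives methyl (Z)-7-[(1R,2R,3R,5S)-3,5-bis(tert-butyldimethylsilyloxy)-2-[(1E)-3-(hydroxyimino)oct-1-enyl]cyclopentyl]hept-5-enoate F7; the ester enolate formed alongside is reprotonated on quench. Reductive deoximation with aqueous TiCl3 and NH4OAc in THF then gives 18.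

## Further compounds

F1 | step 9 | (3aR,4R,5R,6aS)-2-oxo-4-[(E)-3-oxooct-1-enyl]hexahydro-2H-cyclopenta[b]furan-5-yl benzoate | CCCCCC(=O)/C=C/[C@@H]1[C@@H](CC(=O)O2)[C@@H]2C[C@H]1OC(=O)c1ccccc1
F2 | step 9 | (3aR,4R,5R,6aS)-4-[(E)-3-hydroxyoct-1-enyl]-2-oxohexahydro-2H-cyclopenta[b]furan-5-yl benzoate (C15 epimers) | CCCCCC(O)/C=C/[C@@H]1[C@@H](CC(=O)O2)[C@@H]2C[C@H]1OC(=O)c1ccccc1
F3 | step 9 | (3aR,4R,5R,6aS)-5-hydroxy-4-[(E)-3-hydroxyoct-1-enyl]hexahydro-2H-cyclopenta[b]furan-2-one (C15 epimers) | CCCCCC(O)/C=C/[C@@H]1[C@@H](CC(=O)O2)[C@@H]2C[C@H]1O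
F4 | step 9 | (3aR,4R,5R,6aS)-4-[(E)-3-hydroxyoct-1-enyl]hexahydro-2H-cyclopenta[b]furan-2,5-diol (C15 epimers, both anomers) | CCCCCC(O)/C=C/[C@@H]1[C@@H](CC(O)O2)[C@@H]2C[C@H]1O
F5 | step 9 | (Z)-7-[(1R,2R,3R,5S)-3,5-dihydroxy-2-[(E)-3-hydroxyoct-1-enyl]cyclopentyl]hept-5-enoic acid (C15 epimers) | CCCCCC(O)/C=C/[C@@H]1[C@@H](C/C=C\CCCC(=O)O)[C@@H](O)C[C@H]1O
F6 | step 2 | (3aR,4S,5R,6aS)-4-[1-hydroxy-2-(trimethylsilyl)ethyl]-2-oxohexahydro-2H-cyclopenta[b]furan-5-yl benzoate (carbinol epimers) | C[Si](C)(C)CC(O)[C@@H]1[C@@H](CC(=O)O2)[C@@H]2C[C@H]1OC(=O)c1ccccc1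
F7 | step 10 | methyl (Z)-7-[(1R,2R,3R,5S)-3,5-bis(tert-butyldimethylsilyloxy)-2-[(1E)-3-(hydroxyimino)oct-1-enyl]cyclopentyl]hept-5-enoate | CCCCCC(=NO)/C=C/[C@@H]1[C@@H](C/C=C\CCCC(=O)OC)[C@@H](O[Si](C)(C)C(C)(C)C)C[C@H]1O[Si](C)(C)C(C)(C)C
A1 | alternative 1 | arachidonic acid, (5Z,8Z,11Z,14Z)-icosa-5,8,11,14-tetraenoic acid | CCCCC/C=C\C/C=C\C/C=C\C/C=C\CCCC(=O)O
A2 | alternative 1 | prostaglandin G2 | CCCCC[C@H](OO)/C=C/[C@@H]1[C@@H](C/C=C\CCCC(=O)O)[C@@H]2C[C@H]1OO2
A3 | alternative 2 | methyl (Z)-7-[3-acetoxy-6-(3-pentyloxiran-2-yl)bicyclo[3.1.0]hexan-2-yl]hept-5-enoate (cyclopropane on the beta face; C13 and oxirane configurations left open) | CCCCCC1OC1C2[C@@H]3[C@@H](C/C=C\CCCC(=O)OC)[C@@H](OC(C)=O)C[C@H]23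
A4 | alternative 2 | prostaglandin F2alpha methyl ester 9-acetate (C15 epimers) | CCCCCC(O)/C=C/[C@@H]1[C@@H](C/C=C\CCCC(=O)OC)[C@@H](OC(C)=O)C[C@H]1O
A5 | alternative 3 | (2R,3R)-2-[2-(tert-butyldimethylsilyloxy)ethyl]-3-[(4-methoxybenzyloxy)methyl]pent-4-ynal | COc1ccc(COC[C@@H](C#C)[C@@H](CCO[Si](C)(C)C(C)(C)C)C=O)cc1
A6 | alternative 3 | (4S,5R)-5-[2-(tert-butyldimethylsilyloxy)ethyl]-4-[(4-methoxybenzyloxy)methyl]cyclopent-2-en-1-one | COc1ccc(COC[C@@H]2[C@@H](CCO[Si](C)(C)C(C)(C)C)C(=O)C=C2)cc1
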